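**Plan**

1. Retrosynthesis: the O4 propionate comes off first, then the O3 acetate and the O5 (R)-2-methylbutanoate (both traced to one 3,4-orthoacetate of methyl shikimate); the cyclohexene is then cut at the C1=C2 double bond and the C5–C6 single bond.
2. Enabling feature: C6H2–C1(CO2Me)= is a 2-phosphonoacrylate in disguise, the ring =CH (C2) is a former aldehyde carbon, and C5 is an oxygen-bearing sp3 carbon beside the C4–O stereocentre, so it can be an α-oxy radical held in a temporary O4/O5 dioxolane (trans-4,5-diol of the ring = trans-dioxolane).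
3. Forward: the acetonide of D-ribonolactone is opened to a C1-acid/C5-aldehyde; photoredox decarboxylation gives the dioxolanyl radical, which adds to the acrylate, crosses over to the phosphonate carbanion and closes the only carbocycle by Horner–Wadsworth–Emmons olefination.
4. Stereochemistry: ring C3 and C4 are C4 and C3 of D-ribose (its C1 leaves as CO2, its C2 configuration is erased); C5 is set in the radical addition, anti to the C4 substituent on the dioxolane; the side-chain centre is bought with (R)-2-methylbutanoic acid.
5. The three different esters follow from the cis-3,4/trans-4,5 pattern: cyclic orthoacetate on O3/O4, acylation of O5, opening to the pseudoaxial O3 acetate, propionylation of O4.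

Key step: step 4

Remark: ring positions use shikimate numbering (C1 bears CO2Me, C2 is the ring =CH, C3–C5 carry oxygen, C6 is CH2); acyclic intermediates keep D-ribonic acid numbering; compounds 1, 7 and 11 are taken as purchasable.

**Route**

Step 1
Reactants: 1 2,3-O-isopropylidene-D-ribono-1,4-lactone
Product: 4 4,5-bis-O-(tert-butyldimethylsilyl)-2,3-O-isopropylidene-D-ribonic acid, via potassium 2,3-O-isopropylidene-D-ribonate 2 (not isolated), via TBS ester bis-TBS ether 3 (not isolated)
Conditions: (i) KOH (1.05 equiv), MeOH/H2O, 0 °C→rt, evaporate, toluene azeotrope; (ii) TBSCl (4 equiv), imidazole (8 equiv), DMAP (cat.), DMF, rt→45 °C; (iii) K2CO3, MeOH/THF/H2O, rt; citric acid work-up (pH 4)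
Reagents that add atoms: potassium hydroxide [K+].[OH-]; tert-butyldimethylsilyl chloride CC(C)(C)[Si](C)(C)Cl
Why: saponification of the γ-lactone, exhaustive silylation and selective solvolysis of the labile silyl ester is the standard way to trap a ring-opened hydroxy acid; no stereocentre is formed, and any epimerisation at C2 is harmless because that centre is erased in step 4.

Step 2
Reactants: 4 4,5-bis-O-(tert-butyldimethylsilyl)-2,3-O-isopropylidene-D-ribonic acid
Product: 5 4-O-(tert-butyldimethylsilyl)-2,3-O-isopropylidene-D-ribonic acid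
Conditions: HF·pyridine, pyridine, THF, 0 °C
Reagents that add atoms: none
Why: pyridine-buffered HF·pyridine should cleave the primary TBS ether much faster than the hindered secondary one beside the dioxolane (selective desilylation), leaving the acetonide untouched.

Step 3
Reactants: 5 4-O-(tert-butyldimethylsilyl)-2,3-O-isopropylidene-D-ribonic acid
Product: 6 4-O-(tert-butyldimethylsilyl)-2,3-O-isopropylidene-5-oxo-D-ribonic acid (open-chain aldehydo acid; a protected L-riburonic acid)
Conditions: Dess–Martin periodinane (1.2 equiv), CH2Cl2, 0 °C→rt; aq. Na2S2O3 work-up; used crude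
Reagents that add atoms: none
Why: Dess–Martin oxidation of a primary alcohol stops at the aldehyde under non-aqueous conditions and should not epimerise the α-silyloxy centre.

Step 4
Reactants: 6 4-O-(tert-butyldimethylsilyl)-2,3-O-isopropylidene-5-oxo-D-ribonic acid; 7 trimethyl 2-phosphonoacrylate
Product: 9 methyl 3-O-(tert-butyldimethylsilyl)-4,5-O-isopropylideneshikimate (trans-fused dioxolane; natural shikimate configuration at C3–C5), via Giese adduct phosphonate 8 (not isolated)
Conditions: Ir[dF(CF3)ppy]2(dtbbpy)PF6 (1 mol %), Cs2CO3 (1.2 equiv), 7 (1.3 equiv), degassed DMF (0.02 M), 450 nm LEDs, rt; then dark, rt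
Reagents that add atoms: trimethyl 2-phosphonoacrylate (7) COC(=O)C(=C)P(=O)(OC)OC
Why: Proposed new method: the excited Ir(III) photocatalyst oxidises the caesium carboxylate of 6, CO2 is lost, and the nucleophilic 2,2-dimethyl-1,3-dioxolan-4-yl radical adds to the CH2 terminus of 7; the doubly stabilised adduct radical is reduced by Ir(II) to the phosphonate carbanion of 8, which attacks the aldehyde (future C2) and collapses through the oxaphosphetane to the C1=C2 alkene, so the sequence is redox-neutral and needs only the carbonate base. The closest known reaction types are the photoredox decarboxylative Giese addition of α-oxy acids, radical–polar crossover annulations that end in a polar ring closure, and the base-mediated Michael/Horner–Wadsworth–Emmons annulation of 2-phosphonoacrylates, whose anionic first step is replaced here by a radical one because C5 carries oxygen. The cyclohexene closes by 6-exo-trig addition of the carbanion to the aldehyde carbonyl followed by syn-elimination of dimethyl phosphate, and the alkene geometry is fixed by the ring. The new stereocentre C5 is set in the radical C–C bond formation: the dioxolanyl radical should be attacked anti to the CH(OTBS)CHO substituent on the neighbouring ring carbon, giving the trans-4,5-disubstituted dioxolane (as known for tartrate-derived dioxolanyl radicals), which is the 4,5-trans relationship of shikimate. The step needs this facial selectivity and the preference for cyclisation over protonation or a second Michael addition of the carbanion to 7; the first is secured by the temporary isopropylidene ring, the second by the 1,4-relationship of radical carbon and aldehyde that makes the olefination a six-membered closure, helped by dilution.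

Step 5
Reactants: 9 methyl 3-O-(tert-butyldimethylsilyl)-4,5-O-isopropylideneshikimate
Product: 10 methyl (−)-shikimate
Conditions: p-TsOH·H2O (0.2 equiv), MeOH, rt→40 °C; neutralise, evaporate
Reagents that add atoms: none
Why: acid-catalysed methanolysis should remove both helpers of the key step, the allylic TBS ether and the strained trans-fused acetonide (transacetalisation), while the methyl ester is unchanged in methanol.

Step 6
Reactants: 10 methyl (−)-shikimate; 11 (R)-2-methylbutanoic acid
Product: 13 methyl 3,4-O-(1-methoxyethylidene)-5-O-[(2R)-2-methylbutanoyl]shikimate (mixture at the orthoester carbon), via free 5-OH orthoacetate 12 (not isolated)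
Conditions: MeC(OMe)3 (1.5 equiv), CSA (5 mol %), MeCN, rt; Et3N (0.1 equiv), concentrate; then 11 (1.5 equiv), DCC, DMAP (cat.), CH2Cl2, 0 °C→rt
Reagents that add atoms: trimethyl orthoacetate CC(OC)(OC)OC; (R)-2-methylbutanoic acid (11) OC(=O)[C@H](C)CC
Why: under acid catalysis the cis-3,4-diol should form the five-membered cyclic orthoacetate (as the cis-2,3-diols of rhamnosides and mannosides do), leaving the 5-OH for Steglich esterification with the α-branched acid, whose stereocentre is not touched.

Step 7
Reactants: 13 methyl 3,4-O-(1-methoxyethylidene)-5-O-[(2R)-2-methylbutanoyl]shikimate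
Product: 14 methyl 3-O-acetyl-5-O-[(2R)-2-methylbutanoyl]shikimate
Conditions: AcOH/H2O (4:1), rt, short contact; co-evaporate with toluene
Reagents that add atoms: water O
Why: mild aqueous acid opens the cyclic orthoester through the dioxolan-2-ylium ion and its hemiorthoester to the ester on the pseudoaxial oxygen (O3) and the free equatorial 4-OH, the established regiochemistry for cis-diol orthoesters on six-membered rings.

Step 8
Reactants: 14 methyl 3-O-acetyl-5-O-[(2R)-2-methylbutanoyl]shikimate
Product: 15 methyl (3R,4S,5R)-3-acetoxy-5-{[(2R)-2-methylbutanoyl]oxy}-4-(propanoyloxy)cyclohex-1-ene-1-carboxylate (CNP0403577.1)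
Conditions: (EtCO)2O (1.5 equiv), pyridine, DMAP (5 mol %), CH2Cl2, 0 °C
Reagents that add atoms: propanoic anhydride CCC(=O)OC(=O)CC
Why: DMAP-catalysed acylation of the remaining secondary alcohol with the anhydride is fast at 0 °C and should outrun acetyl migration from O3 to O4.

**Compound list**

1 | 2,3-O-isopropylidene-D-ribono-1,4-lactone | O=C1[C@@H]2OC(C)(C)O[C@@H]2[C@@H](CO)O1 | starting material
2 | potassium 2,3-O-isopropylidene-D-ribonate | [K+].[O-]C(=O)[C@@H]1OC(C)(C)O[C@@H]1[C@@H](CO)O | intermediate
3 | tert-butyldimethylsilyl 4,5-bis-O-(tert-butyldimethylsilyl)-2,3-O-isopropylidene-D-ribonate | CC(C)(C)[Si](C)(C)OC(=O)[C@@H]1OC(C)(C)O[C@@H]1[C@@H](CO[Si](C)(C)C(C)(C)C)O[Si](C)(C)C(C)(C)C | intermediate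
4 | 4,5-bis-O-(tert-butyldimethylsilyl)-2,3-O-isopropylidene-D-ribonic acid | OC(=O)[C@@H]1OC(C)(C)O[C@@H]1[C@@H](CO[Si](C)(C)C(C)(C)C)O[Si](C)(C)C(C)(C)C | intermediate
5 | 4-O-(tert-butyldimethylsilyl)-2,3-O-isopropylidene-D-ribonic acid | OC(=O)[C@@H]1OC(C)(C)O[C@@H]1[C@@H](CO)O[Si](C)(C)C(C)(C)C | intermediate
6 | 4-O-(tert-butyldimethylsilyl)-2,3-O-isopropylidene-5-oxo-D-ribonic acid (aldehydo acid) | OC(=O)[C@@H]1OC(C)(C)O[C@@H]1[C@@H](C=O)O[Si](C)(C)C(C)(C)C | intermediate
7 | trimethyl 2-phosphonoacrylate (methyl 2-(dimethoxyphosphoryl)acrylate) | COC(=O)C(=C)P(=O)(OC)OC | starting material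
8 | methyl 2-(dimethoxyphosphoryl)-3-{trans-5-[(S)-1-(tert-butyldimethylsilyloxy)-2-oxoethyl]-2,2-dimethyl-1,3-dioxolan-4-yl}propanoate (Giese adduct, formed as its carbanion; mixture at the P-bearing carbon) | COC(=O)C(P(=O)(OC)OC)C[C@H]1OC(C)(C)O[C@@H]1[C@@H](C=O)O[Si](C)(C)C(C)(C)C | intermediate
9 | methyl 3-O-(tert-butyldimethylsilyl)-4,5-O-isopropylideneshikimate | CC1(C)O[C@@H]2[C@H](O[Si](C)(C)C(C)(C)C)C=C(C(=O)OC)C[C@H]2O1 | intermediate
10 | methyl (−)-shikimate, methyl (3R,4S,5R)-3,4,5-trihydroxycyclohex-1-ene-1-carboxylate | O[C@@H]1[C@H](O)C=C(C(=O)OC)C[C@H]1O | intermediate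
11 | (R)-2-methylbutanoic acid | OC(=O)[C@H](C)CC | starting material
12 | methyl 3,4-O-(1-methoxyethylidene)shikimate (5-OH free; mixture at the orthoester carbon) | COC1(C)O[C@@H]2[C@H](O1)C=C(C(=O)OC)C[C@H]2O | intermediate
13 | methyl 3,4-O-(1-methoxyethylidene)-5-O-[(2R)-2-methylbutanoyl]shikimate | COC1(C)O[C@@H]2[C@H](O1)C=C(C(=O)OC)C[C@H]2OC(=O)[C@H](C)CC | intermediate
14 | methyl (3R,4S,5R)-3-acetoxy-4-hydroxy-5-{[(2R)-2-methylbutanoyl]oxy}cyclohex-1-ene-1-carboxylate | O[C@@H]1[C@H](OC(C)=O)C=C(C(=O)OC)C[C@H]1OC(=O)[C@H](C)CC | intermediate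
15 | methyl (3R,4S,5R)-3-acetoxy-5-{[(2R)-2-methylbutanoyl]oxy}-4-(propanoyloxy)cyclohex-1-ene-1-carboxylate | CCC(=O)O[C@@H]1[C@H](OC(C)=O)C=C(C(=O)OC)C[C@H]1OC(=O)[C@H](C)CC | target

**Step count and risks**

Total steps: 8. Longest linear sequence: 8 steps (1 → 15).

Steps most likely to fail:

1. Step 4. The domino may break off between its radical and polar halves: the phosphonate carbanion may be protonated without ring closure or add to a second molecule of 7. The α-silyloxy aldehyde may also epimerise or undergo β-elimination under carbonate during irradiation. The fallback uses known reaction types only, separates the radical and polar events and brings in the aldehyde after the radical step. It sets out from 4. Photoredox decarboxylative Giese addition of 4 to 7 (Ir photocatalyst, K2HPO4, DMF, blue LEDs) should give the bis-silyl phosphonate F1 with the same trans-dioxolane. HF·pyridine should then free the primary alcohol F2, and Dess–Martin oxidation should give aldehyde 8, now isolated. LiCl/DBU in MeCN (Masamune–Roush conditions) should close the ring to 9, where the route is rejoined.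

2. Step 7. The orthoester opening may leak to the other regioisomer (acetate on O4), or the acetate may migrate from O3 to the free 4-OH, which would end in the transposed acetate/propionate pattern. The fallback places the propionate first by catalyst-controlled acylation of the equatorial hydroxyl. It sets out from 10. 2,2-Dimethoxypropane/CSA in acetone should give methyl 3,4-O-isopropylideneshikimate F3. DCC/DMAP with 11 should give the 5-O-acyl acetonide F4, and aqueous acetic acid should free the 3,4-diol F5. Propanoyl chloride with iPr2NEt and catalytic 2-aminoethyl diphenylborinate in MeCN should acylate the equatorial O4 of the cis-diol to give the 4-O-propanoyl 3-alcohol F6. Ac2O/pyridine/DMAP then gives 15, where the route is rejoined.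

3. Step 2. The liberated 5-hydroxy acid may close to the δ-lactone, the discrimination between primary and secondary silyl ether may be incomplete, and in the following oxidation the aldehydo acid may over-oxidise through its cyclic pseudo-acid form. The fallback masks the carboxyl group so that no free hydroxy acid is handled. It sets out from 4. BnBr/K2CO3 in DMF should give benzyl 4,5-bis-O-(tert-butyldimethylsilyl)-2,3-O-isopropylidene-D-ribonate F7. HF·pyridine should give the primary alcohol, benzyl 4-O-(tert-butyldimethylsilyl)-2,3-O-isopropylidene-D-ribonate F8, and Dess–Martin oxidation should give its 5-aldehyde F9. Hydrogenolysis (H2, Pd/C, EtOAc) then gives 6, where the route is rejoined.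

**Further compounds**

F1 | step 4 | methyl 2-(dimethoxyphosphoryl)-3-{trans-5-[(R)-1,2-bis(tert-butyldimethylsilyloxy)ethyl]-2,2-dimethyl-1,3-dioxolan-4-yl}propanoate | COC(=O)C(P(=O)(OC)OC)C[C@H]1OC(C)(C)O[C@@H]1[C@@H](CO[Si](C)(C)C(C)(C)C)O[Si](C)(C)C(C)(C)C
F2 | step 4 | methyl 2-(dimethoxyphosphoryl)-3-{trans-5-[(R)-1-(tert-butyldimethylsilyloxy)-2-hydroxyethyl]-2,2-dimethyl-1,3-dioxolan-4-yl}propanoate | COC(=O)C(P(=O)(OC)OC)C[C@H]1OC(C)(C)O[C@@H]1[C@@H](CO)O[Si](C)(C)C(C)(C)C
F3 | step 7 | methyl 3,4-O-isopropylideneshikimate | CC1(C)O[C@@H]2[C@H](O1)C=C(C(=O)OC)C[C@H]2O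
F4 | step 7 | methyl 3,4-O-isopropylidene-5-O-[(2R)-2-methylbutanoyl]shikimate | CC1(C)O[C@@H]2[C@H](O1)C=C(C(=O)OC)C[C@H]2OC(=O)[C@H](C)CC
F5 | step 7 | methyl 5-O-[(2R)-2-methylbutanoyl]shikimate | O[C@@H]1[C@H](O)C=C(C(=O)OC)C[C@H]1OC(=O)[C@H](C)CC
F6 | step 7 | methyl 5-O-[(2R)-2-methylbutanoyl]-4-O-propanoylshikimate | CCC(=O)O[C@@H]1[C@H](O)C=C(C(=O)OC)C[C@H]1OC(=O)[C@H](C)CC
F7 | step 2 | benzyl 4,5-bis-O-(tert-butyldimethylsilyl)-2,3-O-isopropylidene-D-ribonate | O=C(OCc1ccccc1)[C@@H]1OC(C)(C)O[C@@H]1[C@@H](CO[Si](C)(C)C(C)(C)C)O[Si](C)(C)C(C)(C)C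
F8 | step 2 | benzyl 4-O-(tert-butyldimethylsilyl)-2,3-O-isopropylidene-D-ribonate | O=C(OCc1ccccc1)[C@@H]1OC(C)(C)O[C@@H]1[C@@H](CO)O[Si](C)(C)C(C)(C)C
F9 | step 2 | benzyl 4-O-(tert-butyldimethylsilyl)-2,3-O-isopropylidene-5-oxo-D-ribonate | O=C(OCc1ccccc1)[C@@H]1OC(C)(C)O[C@@H]1[C@@H](C=O)O[Si](C)(C)C(C)(C)C
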